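**Plan**
- Cuts: the two aryl ether bonds O1–C8a and O1''–C8a'' (alkoxide SNAr on ortho-fluoro aryl ketones), then the two aryl–carbonyl bonds C4–C4a and C4''–C4a'' (aryllithium plus lactone). This uncovers the twofold-symmetric bis-γ-lactone 9, which is cut at its two benzylic C–O bonds (oxidative lactonisation) and at the central C3–C3'' bond (oxidative enolate dimerisation).
- Enabling feature: the 1,4-diketone C4–C3–C3''–C4'' with carbinol carbons C2 and C2'' is a doubly ring-opened 2,6-diaryl-3,7-dioxabicyclo[3.3.0]octane-4,8-dione, and a 2,3-cis flavanone ring corresponds to an exo-aryl γ-lactone. Each ring oxygen sits on a carbon β to a ketone whose arene carbon C8a/C8a'' is ortho to that carbonyl, so a fluorine there is displaced through a six-membered transition state without touching C2/C2''.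
- Forward order: imide 3 → dimer 5 (C3–C3'') → diacid 7 → bis-lactone 9 (both γ-lactone rings) → two different ortho-fluoroaryllithiums open the two lactones (19) → both pyranone rings close in one operation (22) → deprotection (24).
- Stereochemistry: the purchased (R)-oxazolidinone sets C3 and C3'' in the dimerisation; these relay to C2 and C2'' in the double lactonisation (allylic strain, exo aryl); all four centres are then carried unchanged to the target.

Key step: step 9

Remark: the SMILES is read as (2R,3R,2''R,3''R), with the 2-aryl group and the 3-substituent cis in both chromanone rings. Unprimed locants denote unit 1 (the 5,7-dihydroxy half) and double-primed locants unit 2 (the 5-hydroxy-7-methoxy half). Compound 19 is drawn open-chain although it can sit partly in its five-membered lactol forms. Its dilithium dialkoxide 20 is likewise drawn open-chain, the form that undergoes ring closure.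

**Route**

Step 1
Reactants: 1 3-(4-methoxyphenyl)propanoyl chloride; 2 (R)-4-benzyl-1,3-oxazolidin-2-one
Product: 3 (R)-4-benzyl-3-[3-(4-methoxyphenyl)propanoyl]-1,3-oxazolidin-2-one
Conditions: Et3N, DMAP (cat.), CH2Cl2, 0 °C → rt
Reagents that add atoms: none
Why: DMAP-catalysed N-acylation of an oxazolidinone by an acid chloride is a standard entry to N-acyl oxazolidinones and touches no stereocentre.

Step 2
Reactants: 3 (R)-4-benzyl-3-[3-(4-methoxyphenyl)propanoyl]-1,3-oxazolidin-2-one (two molecules)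
Product: 5 (2S,3S)-1,4-bis[(R)-4-benzyl-2-oxo-1,3-oxazolidin-3-yl]-2,3-bis(4-methoxybenzyl)butane-1,4-dione, via lithium Z-enolate 4 (not isolated)
Conditions: LiN(i-Pr)2, THF, −78 °C; TiCl4 (1.0 equiv), −78 °C → rt
Reagents that add atoms: none
Why: Oxidative homocoupling of a chiral N-acyl oxazolidinone enolate: the chelated Z-enolate 4 passes to a tetravalent titanium enolate that releases titanium trichloride and an α-carbonyl radical, and each unit is joined on the face away from the auxiliary benzyl group (the facial sense of Evans alkylation), so both new centres should be S and the twofold-symmetric dimer should predominate and be freed of minor diastereomers by crystallisation.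

Step 3
Reactants: 5 (2S,3S)-1,4-bis[(R)-4-benzyl-2-oxo-1,3-oxazolidin-3-yl]-2,3-bis(4-methoxybenzyl)butane-1,4-dione
Product: 7 (2S,3S)-2,3-bis(4-methoxybenzyl)butanedioic acid, via diperoxy acid 6 (not isolated)
Conditions: LiOH, H2O2, THF/H2O, 0 °C; Na2SO3 (aq); HCl to pH 2
Reagents that add atoms: hydrogen peroxide, OO
Why: Lithium hydroperoxide attacks the exocyclic imide carbonyl selectively (standard Evans auxiliary cleavage), sulfite reduces the peracid 6, the α-centres should not epimerise under these mild conditions, and the auxiliary is recovered.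

Step 4
Reactants: 7 (2S,3S)-2,3-bis(4-methoxybenzyl)butanedioic acid
Product: 9 (1R,2R,5R,6R)-2,6-bis(4-methoxyphenyl)-3,7-dioxabicyclo[3.3.0]octane-4,8-dione, via monolactone acid 8 (not isolated)
Conditions: DDQ (2.4 equiv), AcOH, 1,4-dioxane, 80 °C
Reagents that add atoms: none
Why: DDQ abstracts hydride from each benzylic CH2 para to the methoxy group and the p-quinoid cation is trapped 5-exo by the distal carboxyl group (oxidative benzylic lactonisation); allylic strain holds the C–H of the adjacent stereocentre in the plane of the cation, so each aryl group should end trans to the neighbouring carbonyl-bearing carbon (exo on the cis-fused bicycle that the 2S,3S backbone enforces), which sets the two benzylic centres as R.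

Step 5
Reactants: 10 1-fluoro-3,5-dimethoxybenzene
Product: 11 2-bromo-1-fluoro-3,5-dimethoxybenzene
Conditions: NBS, MeCN, 0 °C → rt
Reagents that add atoms: N-bromosuccinimide, O=C1CCC(=O)N1Br
Why: Electrophilic bromination of the doubly activated arene should go para to one methoxy and ortho to the other at the less hindered position next to fluorine and not between the two methoxy groups.

Step 6
Reactants: 12 5-fluorobenzene-1,3-diol
Product: 13 1,3-bis(benzyloxy)-5-fluorobenzene
Conditions: BnBr, K2CO3, DMF, 60 °C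
Reagents that add atoms: benzyl bromide, BrCc1ccccc1
Why: Williamson etherification of both phenols gives benzyl ethers that can later be removed without base.

Step 7
Reactants: 13 1,3-bis(benzyloxy)-5-fluorobenzene
Product: 14 1,5-bis(benzyloxy)-2-bromo-3-fluorobenzene
Conditions: NBS, MeCN, 0 °C → rt
Reagents that add atoms: N-bromosuccinimide, O=C1CCC(=O)N1Br
Why: As in step 5, bromination should occur ortho to fluorine and para to one benzyloxy group, the site between the two bulky benzyloxy groups being the most hindered.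

Step 8
Reactants: 9 (1R,2R,5R,6R)-2,6-bis(4-methoxyphenyl)-3,7-dioxabicyclo[3.3.0]octane-4,8-dione; 11 2-bromo-1-fluoro-3,5-dimethoxybenzene; 14 1,5-bis(benzyloxy)-2-bromo-3-fluorobenzene
Product: 19 (2R,3R)-1-[2,4-bis(benzyloxy)-6-fluorophenyl]-4-(2-fluoro-4,6-dimethoxyphenyl)-2,3-bis[(R)-hydroxy(4-methoxyphenyl)methyl]butane-1,4-dione, via aryllithium 15 (not isolated), via mono-lactolate 16 (not isolated), via aryllithium 17 (not isolated), via bis-lactolate 18 (not isolated)
Conditions: 11, n-BuLi, THF, −78 °C, then 9 (1.0 equiv), −78 °C; then 14/n-BuLi (premixed in THF at −78 °C, 1.3 equiv), −78 °C; AcOH, −78 °C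
Reagents that add atoms: none
Why: Bromine–lithium exchange gives ortho-fluoroaryllithiums that are stable at −78 °C, and aryllithium addition to a lactone stops at the lithium lactolate (as in aryl C-glycoside lactol synthesis); the two carbonyls of 9 are homotopic so the first addition needs no site selectivity, the anionic and hindered mono-adduct 16 should react more slowly than 9, the second aryllithium opens the remaining lactone, no stereocentre is touched, and symmetric bis-adducts are removed by chromatography.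

Step 9
Reactants: 19 (2R,3R)-1-[2,4-bis(benzyloxy)-6-fluorophenyl]-4-(2-fluoro-4,6-dimethoxyphenyl)-2,3-bis[(R)-hydroxy(4-methoxyphenyl)methyl]butane-1,4-dione
Product: 22 (2R,3R)-5,7-bis(benzyloxy)-3-[(2R,3R)-5,7-dimethoxy-2-(4-methoxyphenyl)-4-oxo-3,4-dihydro-2H-chromen-3-yl]-2-(4-methoxyphenyl)-2,3-dihydro-4H-chromen-4-one, via dilithium dialkoxide 20 (not isolated), via half-closed alkoxide 21 (not isolated)
Conditions: LiN(SiMe3)2 (2.05 equiv), THF/DMPU, −78 → 0 °C; NH4Cl (aq)
Reagents that add atoms: none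
Why: Deprotonation of both carbinols gives the open-chain dilithium dialkoxide 20 (in equilibrium with its lactolate ring tautomers); each alkoxide adds to the fluorine-bearing carbon ortho to its own ketone, giving a Meisenheimer complex stabilised by that carbonyl and inductively by the two meta alkoxy groups, and loss of lithium fluoride forms O1–C8a (half-closed alkoxide 21) and then O1''–C8a''. The closest known reaction type is the intramolecular SNAr cyclisation of 3-hydroxy-1-(2-fluoroaryl) ketones to chroman-4-ones. Both rings close as six-membered rings by attack at the arene carbon ortho to the acyl group (formally 6-exo-trig, the charge being pushed out of the new ring). No stereocentre is formed: C2, C3, C3'' and C2'' come unchanged from 9, and because the oxygen–aryl bond and not the O–C2 bond is made, the 2,3-cis geometry that a reversible oxa-Michael closure would lose is kept. The step needs each alkoxide to choose its own arene (six-membered transition state against seven for the other arene) and SNAr to outrun retro-aldol cleavage and C3 enolisation; the lithium counter-ion, the low temperature and the consumption of the base as lithium fluoride while the rings form should secure this.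

Step 10
Reactants: 22 (2R,3R)-5,7-bis(benzyloxy)-3-[(2R,3R)-5,7-dimethoxy-2-(4-methoxyphenyl)-4-oxo-3,4-dihydro-2H-chromen-3-yl]-2-(4-methoxyphenyl)-2,3-dihydro-4H-chromen-4-one
Product: 24 (2R,3R)-5,7-dihydroxy-3-[(2R,3R)-5-hydroxy-7-methoxy-2-(4-methoxyphenyl)-4-oxo-3,4-dihydro-2H-chromen-3-yl]-2-(4-methoxyphenyl)-2,3-dihydro-4H-chromen-4-one, via tris(dichloroboryl) ether 23 (not isolated)
Conditions: BCl3 (6 equiv), C6HMe5, CH2Cl2, −78 → 0 °C; H2O
Reagents that add atoms: none
Why: BCl3 cleaves aryl benzyl ethers at low temperature with pentamethylbenzene as benzyl cation scavenger and, through chelation to the C4'' carbonyl, the peri 5''-methyl ether, while the unchelated 7''- and anisyl methyl ethers should survive; the non-basic medium spares the base-labile cis C2/C3 centres and the boron aryloxides 23 are hydrolysed on work-up.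

**Compound list**

1 | 3-(4-methoxyphenyl)propanoyl chloride | COc1ccc(CCC(Cl)=O)cc1 | starting material
2 | (R)-4-benzyl-1,3-oxazolidin-2-one | O=C1N[C@H](Cc2ccccc2)CO1 | starting material
3 | (R)-4-benzyl-3-[3-(4-methoxyphenyl)propanoyl]-1,3-oxazolidin-2-one | COc1ccc(CCC(=O)N2[C@H](Cc3ccccc3)COC2=O)cc1 | intermediate
4 | lithium (Z)-enolate of 3 | COc1ccc(C/C=C(\O[Li])N2[C@H](Cc3ccccc3)COC2=O)cc1 | intermediate
5 | (2S,3S)-1,4-bis[(R)-4-benzyl-2-oxo-1,3-oxazolidin-3-yl]-2,3-bis(4-methoxybenzyl)butane-1,4-dione | COc1ccc(C[C@H](C(=O)N2[C@H](Cc3ccccc3)COC2=O)[C@@H](C(=O)N2[C@H](Cc3ccccc3)COC2=O)Cc2ccc(OC)cc2)cc1 | intermediate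
6 | (2S,3S)-2,3-bis(4-methoxybenzyl)butanediperoxoic acid | COc1ccc(C[C@H](C(=O)OO)[C@@H](C(=O)OO)Cc2ccc(OC)cc2)cc1 | intermediate
7 | (2S,3S)-2,3-bis(4-methoxybenzyl)butanedioic acid | COc1ccc(C[C@H](C(=O)O)[C@@H](C(=O)O)Cc2ccc(OC)cc2)cc1 | intermediate
8 | (2R,3R,4S)-4-(4-methoxybenzyl)-2-(4-methoxyphenyl)-5-oxotetrahydrofuran-3-carboxylic acid | COc1ccc([C@@H]2OC(=O)[C@@H](Cc3ccc(OC)cc3)[C@H]2C(=O)O)cc1 | intermediate
9 | (1R,2R,5R,6R)-2,6-bis(4-methoxyphenyl)-3,7-dioxabicyclo[3.3.0]octane-4,8-dione | COc1ccc([C@@H]2OC(=O)[C@@H]3[C@H]2C(=O)O[C@H]3c2ccc(OC)cc2)cc1 | intermediate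
10 | 1-fluoro-3,5-dimethoxybenzene | COc1cc(F)cc(OC)c1 | starting material
11 | 2-bromo-1-fluoro-3,5-dimethoxybenzene | COc1cc(OC)c(Br)c(F)c1 | intermediate
12 | 5-fluorobenzene-1,3-diol | Oc1cc(O)cc(F)c1 | starting material
13 | 1,3-bis(benzyloxy)-5-fluorobenzene | Fc1cc(OCc2ccccc2)cc(OCc2ccccc2)c1 | intermediate
14 | 1,5-bis(benzyloxy)-2-bromo-3-fluorobenzene | Fc1cc(OCc2ccccc2)cc(OCc2ccccc2)c1Br | intermediate
15 | 2-fluoro-4,6-dimethoxyphenyllithium | [Li]c1c(F)cc(OC)cc1OC | intermediate
16 | lithium lactolate from addition of 15 to one lactone carbonyl of 9 (configuration at the new hemiketal carbon not defined) | COc1ccc([C@@H]2OC(O[Li])(c3c(F)cc(OC)cc3OC)[C@@H]3[C@H]2C(=O)O[C@H]3c2ccc(OC)cc2)cc1 | intermediate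
17 | 2,4-bis(benzyloxy)-6-fluorophenyllithium | [Li]c1c(F)cc(OCc2ccccc2)cc1OCc1ccccc1 | intermediate
18 | dilithium bis-lactolate from addition of 17 to the remaining lactone carbonyl of 16 (ring tautomer of dialkoxide 20; hemiketal carbons not defined) | COc1ccc([C@@H]2OC(O[Li])(c3c(F)cc(OC)cc3OC)[C@@H]3[C@H]2C(O[Li])(c2c(F)cc(OCc4ccccc4)cc2OCc2ccccc2)O[C@H]3c2ccc(OC)cc2)cc1 | intermediate
19 | (2R,3R)-1-[2,4-bis(benzyloxy)-6-fluorophenyl]-4-(2-fluoro-4,6-dimethoxyphenyl)-2,3-bis[(R)-hydroxy(4-methoxyphenyl)methyl]butane-1,4-dione | COc1ccc([C@H](O)[C@H](C(=O)c2c(F)cc(OCc3ccccc3)cc2OCc2ccccc2)[C@@H](C(=O)c2c(F)cc(OC)cc2OC)[C@@H](O)c2ccc(OC)cc2)cc1 | intermediate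
20 | open-chain dilithium dialkoxide of 19 | COc1ccc([C@H](O[Li])[C@H](C(=O)c2c(F)cc(OCc3ccccc3)cc2OCc2ccccc2)[C@@H](C(=O)c2c(F)cc(OC)cc2OC)[C@@H](O[Li])c2ccc(OC)cc2)cc1 | intermediate
21 | half-closed lithium alkoxide (pyranone ring of unit 1 closed, unit 2 still open; the order of the two closures is immaterial) | COc1ccc([C@@H]2Oc3cc(OCc4ccccc4)cc(OCc4ccccc4)c3C(=O)[C@@H]2[C@@H](C(=O)c2c(F)cc(OC)cc2OC)[C@@H](O[Li])c2ccc(OC)cc2)cc1 | intermediate
22 | (2R,3R)-5,7-bis(benzyloxy)-3-[(2R,3R)-5,7-dimethoxy-2-(4-methoxyphenyl)-4-oxo-3,4-dihydro-2H-chromen-3-yl]-2-(4-methoxyphenyl)-2,3-dihydro-4H-chromen-4-one | COc1ccc([C@@H]2Oc3cc(OCc4ccccc4)cc(OCc4ccccc4)c3C(=O)[C@@H]2[C@H]2C(=O)c3c(OC)cc(OC)cc3O[C@H]2c2ccc(OC)cc2)cc1 | intermediate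
23 | 5,7,5''-tris(dichloroboryl) ether of the target | COc1ccc([C@@H]2Oc3cc(OB(Cl)Cl)cc(OB(Cl)Cl)c3C(=O)[C@@H]2[C@H]2C(=O)c3c(OB(Cl)Cl)cc(OC)cc3O[C@H]2c2ccc(OC)cc2)cc1 | intermediate
24 | (2R,3R)-5,7-dihydroxy-3-[(2R,3R)-5-hydroxy-7-methoxy-2-(4-methoxyphenyl)-4-oxo-3,4-dihydro-2H-chromen-3-yl]-2-(4-methoxyphenyl)-2,3-dihydro-4H-chromen-4-one | COc1ccc([C@@H]2Oc3cc(O)cc(O)c3C(=O)[C@@H]2[C@H]2C(=O)c3c(O)cc(OC)cc3O[C@H]2c2ccc(OC)cc2)cc1 | target

**Count and risks**

Total steps: 10. Longest linear sequence: 7 steps (1, 2, 3, 4, 8, 9, 10).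

Steps most likely to fail:

1. Step 9. The free alkoxides may undergo retro-aldol cleavage and re-addition, or enolisation at C3/C3'', faster than ring closure, which would erode the cis configuration. Fallback: setting out from 19, both carbinols are silylated (Me3SiCl, imidazole, CH2Cl2) to (2R,3R)-1-[2,4-bis(benzyloxy)-6-fluorophenyl]-4-(2-fluoro-4,6-dimethoxyphenyl)-2,3-bis[(R)-(4-methoxyphenyl)(trimethylsilyloxy)methyl]butane-1,4-dione F1. The rings are then closed by fluoride-catalysed desilylative SNAr (CsF cat., DMF, rt), a known coupling of silyl ethers with activated aryl fluorides. Fluoride unmasks one alkoxide at a time and each ring closure returns the fluoride that carries the chain, so no stoichiometric base is present. This comes back to the route at 22.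

2. Step 8. The first aryllithium may add unselectively (double addition beside unreacted 9), or act as a base and open a lactone by β-elimination. Fallback: setting out from 9, both lactones are opened with the single aryllithium 17 (2.4 equiv, THF, −78 °C; AcOH) to the symmetric diketo diol (2R,3R)-1,4-bis[2,4-bis(benzyloxy)-6-fluorophenyl]-2,3-bis[(R)-hydroxy(4-methoxyphenyl)methyl]butane-1,4-dione F2. LiN(SiMe3)2 closes both rings to the tetra-O-benzyl biflavanone (2R,3R)-5,7-bis(benzyloxy)-3-[(2R,3R)-5,7-bis(benzyloxy)-2-(4-methoxyphenyl)-4-oxo-3,4-dihydro-2H-chromen-3-yl]-2-(4-methoxyphenyl)-2,3-dihydro-4H-chromen-4-one F3. BCl3/C6HMe5 gives the twofold-symmetric tetraphenol (2R,3R)-5,7-dihydroxy-3-[(2R,3R)-5,7-dihydroxy-2-(4-methoxyphenyl)-4-oxo-3,4-dihydro-2H-chromen-3-yl]-2-(4-methoxyphenyl)-2,3-dihydro-4H-chromen-4-one F4. One of its two homotopic, unchelated 7-hydroxyl groups is then methylated with Me3SiCHN2 (1 equiv, MeOH/toluene), the chelated 5-hydroxyls being inert. This comes back to the route at 24; only mono- against bis-methylation remains to be controlled and unreacted F4 is recycled.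

3. Step 4. Hydride abstraction may be incomplete, the benzylic cation may lose a proton to give an arylidene succinic acid, or the exo/endo selectivity of the carboxyl capture may be poor. Fallback: setting out from 7, Wohl–Ziegler bromination (NBS, AIBN, PhCF3, 80 °C) gives the bis(benzylic bromide) (2S,3S)-2,3-bis[bromo(4-methoxyphenyl)methyl]butanedioic acid F5. Its 4-methoxybenzylic bromides ionise and are captured by the carboxyl groups on warming with NaHCO3 in MeCN. This comes back to the route at 9.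

**Further compounds**

F1 | step 9 | (2R,3R)-1-[2,4-bis(benzyloxy)-6-fluorophenyl]-4-(2-fluoro-4,6-dimethoxyphenyl)-2,3-bis[(R)-(4-methoxyphenyl)(trimethylsilyloxy)methyl]butane-1,4-dione | COc1ccc([C@H](O[Si](C)(C)C)[C@H](C(=O)c2c(F)cc(OCc3ccccc3)cc2OCc2ccccc2)[C@@H](C(=O)c2c(F)cc(OC)cc2OC)[C@@H](O[Si](C)(C)C)c2ccc(OC)cc2)cc1
F2 | step 8 | (2R,3R)-1,4-bis[2,4-bis(benzyloxy)-6-fluorophenyl]-2,3-bis[(R)-hydroxy(4-methoxyphenyl)methyl]butane-1,4-dione | COc1ccc([C@H](O)[C@H](C(=O)c2c(F)cc(OCc3ccccc3)cc2OCc2ccccc2)[C@@H](C(=O)c2c(F)cc(OCc3ccccc3)cc2OCc2ccccc2)[C@@H](O)c2ccc(OC)cc2)cc1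
F3 | step 8 | (2R,3R)-5,7-bis(benzyloxy)-3-[(2R,3R)-5,7-bis(benzyloxy)-2-(4-methoxyphenyl)-4-oxo-3,4-dihydro-2H-chromen-3-yl]-2-(4-methoxyphenyl)-2,3-dihydro-4H-chromen-4-one | COc1ccc([C@@H]2Oc3cc(OCc4ccccc4)cc(OCc4ccccc4)c3C(=O)[C@@H]2[C@H]2C(=O)c3c(OCc4ccccc4)cc(OCc4ccccc4)cc3O[C@H]2c2ccc(OC)cc2)cc1
F4 | step 8 | (2R,3R)-5,7-dihydroxy-3-[(2R,3R)-5,7-dihydroxy-2-(4-methoxyphenyl)-4-oxo-3,4-dihydro-2H-chromen-3-yl]-2-(4-methoxyphenyl)-2,3-dihydro-4H-chromen-4-one | COc1ccc([C@@H]2Oc3cc(O)cc(O)c3C(=O)[C@@H]2[C@H]2C(=O)c3c(O)cc(O)cc3O[C@H]2c2ccc(OC)cc2)cc1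
F5 | step 4 | (2S,3S)-2,3-bis[bromo(4-methoxyphenyl)methyl]butanedioic acid (benzylic centres not defined) | COc1ccc(C(Br)[C@H](C(=O)O)[C@@H](C(=O)O)C(Br)c2ccc(OC)cc2)cc1
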